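**Retrosynthetic overview**
1. Target 13 ⇐ ethyl ester 11 (hydride reduction) ⇐ 4,5-dihydrofuran 10: syn-addition of H2 anti to the C8′ benzyl group sets C7 and C8 together and makes the ring all-cis.
2. 10 ⇐ closure of the C9′–OH onto electrophilic C7 with loss of water. C7 is held at the ketone level because closure at the benzylic-cation (quinone-methide) level gives the 7,8-trans ring.
3. Open-chain precursor ⇐ enantioselective radical β–β′ (C8–C8′) union of two C6C3 units: the enamine of arylpropanal 4 plus the α-radical from bromo aroylacetate 6. This sets C8′ (R), the only catalyst-controlled centre.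
4. 4 ⇐ aryl bromide 1 + allyl alcohol 2 (Heck); 6 ⇐ keto ester 5 + NBS.
5. Only one ring is formed, the oxolane, in step 3. The order is C8–C8′ coupling, then O9′→C7 closure, then hydrogen delivery to C7, which is the order of events in lignan biogenesis.

Assumption: lignan numbering is used in the comments (C7–C9 for the 3,4,5-trimethoxyphenyl unit, C7′–C9′ for the 2,4,5-trimethoxybenzyl unit); the sense of induction of the (2R,5S)-imidazolidinone is taken from its reported alkylations with bromomalonates (R aldehydes) and has not been verified for this substrate.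

**Step 1**
Reactants: 1 1-bromo-2,4,5-trimethoxybenzene; 2 allyl alcohol
Product: 4 3-(2,4,5-trimethoxyphenyl)propanal, via enol 3 (not isolated)
Conditions: Pd(OAc)2 (3 mol%), Bu4NCl, NaHCO3, DMF, 90 °C
Reagents that add atoms: none
Why: Heck arylation of allyl alcohol under Jeffery conditions: the aryl group adds to the terminal carbon, β-hydride elimination towards the carbinol gives the enol, and this tautomerises to the saturated aldehyde (no stereocentre).

**Step 2**
Reactants: 5 ethyl 3-oxo-3-(3,4,5-trimethoxyphenyl)propanoate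
Product: 6 ethyl 2-bromo-3-oxo-3-(3,4,5-trimethoxyphenyl)propanoate (racemic)
Conditions: NBS (1.05 equiv), NH4OAc (10 mol%), Et2O, rt
Reagents that add atoms: N-bromosuccinimide, O=C1CCC(=O)N1Br
Why: Electrophilic α-bromination of the β-keto ester through its enol, which is far faster than bromination of the acyl-deactivated ring.

**Step 3**
Reactants: 4 3-(2,4,5-trimethoxyphenyl)propanal (2 equiv); 6 ethyl 2-bromo-3-oxo-3-(3,4,5-trimethoxyphenyl)propanoate
Product: 10 ethyl (4R)-2-(3,4,5-trimethoxyphenyl)-4-[(2,4,5-trimethoxyphenyl)methyl]-4,5-dihydrofuran-3-carboxylate, via keto aldehyde 7 (not isolated), via hydroxy keto ester 8 (not isolated), via hemiketal 9 (not isolated)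
Conditions: (2R,5S)-2-tert-butyl-3,5-dimethylimidazolidin-4-one·TfOH (20 mol%), Ru(bpy)3Cl2 (0.5 mol%), 2,6-lutidine (2 equiv), DMF, blue LED, rt; then EtOH, NaBH4, −78 °C; then HCl/EtOH (excess), 50 °C
Reagents that add atoms: none
Why: Enantioselective photoredox organocatalytic α-alkylation of an aldehyde (MacMillan type), in which the electrophilic C8 radical from 6 adds to the Si face of the E-enamine of 4 (the catalyst C5-methyl blocks the Re face) to form C8–C8′ and set C8′ as R, after which NaBH4 at −78 °C reduces only the aldehyde before it can epimerise or condense to a furan, and acid lets the C9′–OH add to the C7 ketone and lose water (hemiketalisation–dehydration under Korte acyl-lactone-rearrangement conditions, which also return any lactonised material) to give the conjugated dihydrofuran, where the scrambled C8 centre has become sp2.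

**Step 4**
Reactants: 10 ethyl (4R)-2-(3,4,5-trimethoxyphenyl)-4-[(2,4,5-trimethoxyphenyl)methyl]-4,5-dihydrofuran-3-carboxylate
Product: 11 ethyl (2R,3S,4R)-2-(3,4,5-trimethoxyphenyl)-4-[(2,4,5-trimethoxyphenyl)methyl]oxolane-3-carboxylate (all-cis)
Conditions: H2 (20 bar), 10% Pd/C, EtOAc, rt
Reagents that add atoms: none
Why: Heterogeneous syn-hydrogenation of the tetrasubstituted enol-ether C=C delivers both hydrogens to the ring face opposite the C4 benzyl group, which places the aryl group (C2, R) and the ester (C3, S) cis to each other and to the benzyl group.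

**Step 5**
Reactants: 11 ethyl (2R,3S,4R)-2-(3,4,5-trimethoxyphenyl)-4-[(2,4,5-trimethoxyphenyl)methyl]oxolane-3-carboxylate
Product: 13 [(2R,3R,4R)-2-(3,4,5-trimethoxyphenyl)-4-[(2,4,5-trimethoxyphenyl)methyl]oxolan-3-yl]methanol (target), via aldehyde 12 (not isolated)
Conditions: LiAlH4, THF, −20 → 0 °C; Rochelle salt work-up
Reagents that add atoms: none
Why: Hydride reduction of the ester to the primary alcohol is fast at low temperature, so the all-cis C3 centre is not epimerised, and nothing else in the molecule is reducible (the C3 descriptor changes from S to R only through CIP priorities).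

**Compound list**
1 | 1-bromo-2,4,5-trimethoxybenzene | COc1cc(OC)c(OC)cc1Br | starting material
2 | allyl alcohol (prop-2-en-1-ol) | C=CCO | starting material
3 | 3-(2,4,5-trimethoxyphenyl)prop-1-en-1-ol (enol, E/Z) | COc1cc(OC)c(OC)cc1CC=CO | intermediate
4 | 3-(2,4,5-trimethoxyphenyl)propanal | COc1cc(OC)c(OC)cc1CCC=O | intermediate
5 | ethyl 3-oxo-3-(3,4,5-trimethoxyphenyl)propanoate | CCOC(=O)CC(=O)c1cc(OC)c(OC)c(OC)c1 | starting material
6 | ethyl 2-bromo-3-oxo-3-(3,4,5-trimethoxyphenyl)propanoate (racemic) | CCOC(=O)C(Br)C(=O)c1cc(OC)c(OC)c(OC)c1 | intermediate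
7 | ethyl (3R)-4-oxo-2-(3,4,5-trimethoxybenzoyl)-3-[(2,4,5-trimethoxyphenyl)methyl]butanoate (C2 epimers) | CCOC(=O)C(C(=O)c1cc(OC)c(OC)c(OC)c1)[C@H](C=O)Cc1cc(OC)c(OC)cc1OC | intermediate
8 | ethyl (3R)-4-hydroxy-2-(3,4,5-trimethoxybenzoyl)-3-[(2,4,5-trimethoxyphenyl)methyl]butanoate (C2 epimers) | CCOC(=O)C(C(=O)c1cc(OC)c(OC)c(OC)c1)[C@H](CO)Cc1cc(OC)c(OC)cc1OC | intermediate
9 | ethyl (4R)-2-hydroxy-2-(3,4,5-trimethoxyphenyl)-4-[(2,4,5-trimethoxyphenyl)methyl]oxolane-3-carboxylate | CCOC(=O)C1C(O)(c2cc(OC)c(OC)c(OC)c2)OC[C@@H]1Cc1cc(OC)c(OC)cc1OC | intermediate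
10 | ethyl (4R)-2-(3,4,5-trimethoxyphenyl)-4-[(2,4,5-trimethoxyphenyl)methyl]-4,5-dihydrofuran-3-carboxylate | CCOC(=O)C1=C(c2cc(OC)c(OC)c(OC)c2)OC[C@@H]1Cc1cc(OC)c(OC)cc1OC | intermediate
11 | ethyl (2R,3S,4R)-2-(3,4,5-trimethoxyphenyl)-4-[(2,4,5-trimethoxyphenyl)methyl]oxolane-3-carboxylate (all-cis) | COc1cc(OC)c(OC)cc1C[C@H]1CO[C@@H](c2cc(OC)c(OC)c(OC)c2)[C@H]1C(=O)OCC | intermediate
12 | (2R,3S,4R)-2-(3,4,5-trimethoxyphenyl)-4-[(2,4,5-trimethoxyphenyl)methyl]oxolane-3-carbaldehyde | COc1cc(OC)c(OC)cc1C[C@H]1CO[C@@H](c2cc(OC)c(OC)c(OC)c2)[C@H]1C=O | intermediate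
13 | [(2R,3R,4R)-2-(3,4,5-trimethoxyphenyl)-4-[(2,4,5-trimethoxyphenyl)methyl]oxolan-3-yl]methanol | COc1cc(OC)c(OC)cc1C[C@H]1CO[C@@H](c2cc(OC)c(OC)c(OC)c2)[C@H]1CO | target

**Totals**
Total step count: 5. Longest linear sequence: 4 (steps 1, 3, 4, 5).

**Steps most likely to fail, with fallbacks**

Step 3 is the riskiest. The secondary bromo keto ester may transfer Br+ instead of coupling as a radical, keto aldehyde 7 may dehydrate to a furan (losing C8′), and the three-stage one-pot may be low-yielding. The fallback sets out from aldehyde 4 and returns at dihydrofuran 10; it brings the aroyl group in by a polar acylation instead of inside the radical partner. Aldehyde 4 is alkylated under the same photoredox/imidazolidinone conditions with diethyl bromomalonate, the best-precedented partner, to give diethyl 2-[(2R)-1-oxo-3-(2,4,5-trimethoxyphenyl)propan-2-yl]propanedioate F1. NaBH4 in the same flask and an acidic work-up reduce and lactonise it to ethyl (4R)-2-oxo-4-[(2,4,5-trimethoxyphenyl)methyl]oxolane-3-carboxylate F2. Krapcho dealkoxycarbonylation (LiCl, wet DMSO, 150 °C) gives (4R)-4-[(2,4,5-trimethoxyphenyl)methyl]oxolan-2-one F3. Claisen C-acylation of its lithium enolate (LiHMDS 2.2 equiv, then 3,4,5-trimethoxybenzoyl chloride, THF, −78 °C) gives (4R)-3-(3,4,5-trimethoxybenzoyl)-4-[(2,4,5-trimethoxyphenyl)methyl]oxolan-2-one F4. HCl in EtOH at 50 °C then converts F4 by the acyl-lactone rearrangement into 10.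

Step 4 is next. The tetrasubstituted push–pull alkene may react slowly; Pd may cleave the benzylic C2–O bond or migrate the double bond towards C4; and one benzyl group may not give enough facial bias. The fallback sets out from 10 and returns at target 13, reversing the order of reduction and hydrogenation. DIBAL-H (CH2Cl2, −78 °C, Rochelle salt work-up) reduces 10 to [(4R)-2-(3,4,5-trimethoxyphenyl)-4-[(2,4,5-trimethoxyphenyl)methyl]-4,5-dihydrofuran-3-yl]methanol F5. This is hydrogenated homogeneously with Crabtree's catalyst (H2, CH2Cl2, rt). The hydroxymethyl group on the sp2 carbon can bind iridium on either face, so the C4 benzyl group again selects the opposite face and the all-cis alcohol 13 forms directly.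

Step 1 is third. The electron-rich, ortho-substituted aryl bromide may add slowly to Pd, and some branched aldehyde can form. The fallback sets out from bromide 1 and returns at aldehyde 4. Br–Li exchange (n-BuLi, THF, −78 °C) and opening of oxetane with BF3·OEt2 give 3-(2,4,5-trimethoxyphenyl)propan-1-ol F6. Oxidation with TEMPO/PhI(OAc)2 in CH2Cl2 gives 4.

**Further compounds**
F1 | step 3 | diethyl 2-[(2R)-1-oxo-3-(2,4,5-trimethoxyphenyl)propan-2-yl]propanedioate | CCOC(=O)C(C(=O)OCC)[C@H](C=O)Cc1cc(OC)c(OC)cc1OC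
F2 | step 3 | ethyl (4R)-2-oxo-4-[(2,4,5-trimethoxyphenyl)methyl]oxolane-3-carboxylate | CCOC(=O)C1C(=O)OC[C@@H]1Cc1cc(OC)c(OC)cc1OC
F3 | step 3 | (4R)-4-[(2,4,5-trimethoxyphenyl)methyl]oxolan-2-one | O=C1C[C@H](CO1)Cc1cc(OC)c(OC)cc1OC
F4 | step 3 | (4R)-3-(3,4,5-trimethoxybenzoyl)-4-[(2,4,5-trimethoxyphenyl)methyl]oxolan-2-one | O=C1OC[C@H](Cc2cc(OC)c(OC)cc2OC)C1C(=O)c1cc(OC)c(OC)c(OC)c1
F5 | step 4 | [(4R)-2-(3,4,5-trimethoxyphenyl)-4-[(2,4,5-trimethoxyphenyl)methyl]-4,5-dihydrofuran-3-yl]methanol | OCC1=C(c2cc(OC)c(OC)c(OC)c2)OC[C@@H]1Cc1cc(OC)c(OC)cc1OC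
F6 | step 1 | 3-(2,4,5-trimethoxyphenyl)propan-1-ol | COc1cc(OC)c(OC)cc1CCCO
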